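The dihydropyran ring of the dimethylchromanol is read backwards through its aryl–O1–C2(CH3)2 unit: a phenol oxygen next to an acetone carbon, the signature of a Hock/Criegee rearrangement. The precursor is therefore a cumyl-type hydroperoxide in which C2 is still bonded to the aromatic carbon C8a, flanked by an ortho vinyl group (future C3=C4). On acylation, the aryl group shifts from C2 to oxygen, making O1–C8a, and the O-aryl oxocarbenium ion so formed closes onto the vinyl terminus, making C2–C3 and a 2H-chromene. Asymmetric epoxidation/hydrogenolysis sets C3; iridium borylation and an enantioselective palladium-catalysed conjugate addition to a chromone build the (2S)-flavanone.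

Key step: step 5

Assumption: methyl 2-bromo-6-hydroxybenzoate and 7-hydroxy-4H-chromen-4-one are taken as catalogue compounds. Locants O1, C2, C3, C4, C4a, C5–C8, C8a refer to the dimethylchroman unit; "flavanone C2" is the stereocentre of the chroman-4-one.

Step 1
Reactants: 1 methyl 2-bromo-6-hydroxybenzoate
Product: 2 methyl 2-hydroxy-6-vinylbenzoate
Conditions: vinylboronic acid pinacol ester (1.3 equiv), PdCl2(dppf) (3 mol %), K2CO3 (3 equiv), 1,4-dioxane/H2O 4:1, 85 °C
Reagents that add atoms: vinylboronic acid pinacol ester, C=CB1OC(C)(C)C(C)(C)O1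
Why: Suzuki–Miyaura coupling of an aryl bromide activated by the ortho ester, with the phenol carried as its phenoxide and the doubly ortho-substituted ester expected to resist hydrolysis.

Step 2
Reactants: 2 methyl 2-hydroxy-6-vinylbenzoate
Product: 3 2-(2-hydroxy-6-vinylphenyl)propan-2-ol
Conditions: MeMgBr (5 equiv), THF, 0 °C to rt; aq NH4Cl
Reagents that add atoms: methylmagnesium bromide, C[Mg]Br
Why: Double Grignard addition to a salicylate ester, in which chelation of the carbonyl group by the magnesium phenoxide should keep the hindered ester and the ketone formed from it open to the small methyl nucleophile.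

Step 3
Reactants: 3 2-(2-hydroxy-6-vinylphenyl)propan-2-ol
Product: 4 2-{2-[(triisopropylsilyl)oxy]-6-vinylphenyl}propan-2-ol
Conditions: TIPSOTf (1.1 equiv), 2,6-lutidine (2 equiv), CH2Cl2, −78 to 0 °C
Reagents that add atoms: triisopropylsilyl trifluoromethanesulfonate, CC(C)[Si](C(C)C)(C(C)C)OS(=O)(=O)C(F)(F)F
Why: Chemoselective O-silylation of the phenol, the doubly ortho-flanked tertiary alcohol being too hindered to react; the bulky, weakly nucleophilic silyl ether is chosen so that this oxygen cannot intercept the cation of step 5.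

Step 4
Reactants: 4 2-{2-[(triisopropylsilyl)oxy]-6-vinylphenyl}propan-2-ol
Product: 5 2-{2-[(triisopropylsilyl)oxy]-6-vinylphenyl}propan-2-yl hydroperoxide
Conditions: 50% aq H2O2 (10 equiv), H2SO4 (5 mol %), Et2O, 0 °C; washed free of H2O2, dried, used as a CH2Cl2 solution
Reagents that add atoms: hydrogen peroxide, OO
Why: Acid-catalysed perhydrolysis of a tertiary benzylic alcohol (SN1 through the cumyl-type cation), the standard route to cumyl hydroperoxides, under dilute aqueous acid that should be too weak to trigger the rearrangement.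

Step 5
Reactants: 5 2-{2-[(triisopropylsilyl)oxy]-6-vinylphenyl}propan-2-yl hydroperoxide
Product: 8 2,2-dimethyl-8-[(triisopropylsilyl)oxy]-2H-chromene, via peroxy trifluoroacetate 6 (not isolated), via oxocarbenium trifluoroacetate 7 (not isolated)
Conditions: (CF3CO)2O (1.2 equiv), 4 Å molecular sieves, CH2Cl2, −78 to −10 °C; then aq NaHCO3
Reagents that add atoms: none
Why: Proposed new method: trifluoroacetylation of the hydroperoxide gives perester 6, whose O–O bond ionises with a concerted 1,2-shift of the electron-rich aryl group from C2 to oxygen (Criegee variant of the Hock rearrangement), which makes O1–C8a and leaves the O-aryl oxocarbenium ion 7 with trifluoroacetate instead of water as its partner. Ion 7 is a 2-oxonia-hexatriene (C2=O1, C8a=C4a, C4=C3) in which C2 attacks the vinyl terminus C3, making C2–C3 and a C4 benzylic cation stabilised by O1, and loss of a proton from C3 gives the 2H-chromene. The closest known reaction types are the Hock cleavage of cumene hydroperoxide, the Criegee rearrangement of tertiary peresters and the Prins cyclisation of alkenyl oxocarbenium ions; the capture of the rearranged cation by an ortho vinyl group is the part without direct precedent. The pyran ring closes in a 6-endo-trig mode with respect to both the oxocarbenium and the olefin (equivalently a 6π electrocyclisation of the cation). No stereocentre is formed. The step needs aryl rather than methyl migration, which the ortho-silyloxy aryl group secures, and C–C closure rather than fragmentation to phenol and acetone or capture by the neighbouring oxygen, which the water-free acylative activation and the bulky, weakly nucleophilic silyl ether are meant to secure.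

Step 6
Reactants: 8 2,2-dimethyl-8-[(triisopropylsilyl)oxy]-2H-chromene
Product: 9 (3S,4S)-3,4-epoxy-2,2-dimethyl-8-[(triisopropylsilyl)oxy]chroman
Conditions: (S,S)-(salen)MnCl [chloro{(S,S)-N,N'-bis(3,5-di-tert-butylsalicylidene)cyclohexane-1,2-diaminato}manganese] (4 mol %), 4-phenylpyridine N-oxide (0.2 equiv), aq NaOCl (pH 11.3), CH2Cl2, 0 °C
Reagents that add atoms: sodium hypochlorite, [Na+].[O-]Cl
Why: Jacobsen–Katsuki epoxidation, for which 2,2-dimethyl-2H-chromenes are benchmark substrates; the (S,S) catalyst is expected to deliver oxygen to the face that gives the (3S,4S)-epoxide, which fixes the C3 configuration.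

Step 7
Reactants: 9 (3S,4S)-3,4-epoxy-2,2-dimethyl-8-[(triisopropylsilyl)oxy]chroman
Product: 10 (3S)-2,2-dimethyl-8-[(triisopropylsilyl)oxy]chroman-3-ol
Conditions: H2 (1 atm), Pd/C (10 wt %), Et3N (0.1 equiv), EtOAc, rt
Reagents that add atoms: none
Why: Hydrogenolysis of the benzylic C4–O bond of the aryl epoxide, which leaves the C3–O bond and hence the (3S) configuration untouched.

Step 8
Reactants: 10 (3S)-2,2-dimethyl-8-[(triisopropylsilyl)oxy]chroman-3-ol
Product: 12 [(3S)-3-hydroxy-2,2-dimethyl-8-[(triisopropylsilyl)oxy]chroman-6-yl]boronic acid, via pinacol boronate 11 (not isolated)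
Conditions: [Ir(OMe)(cod)]2 (1.5 mol %), 4,4'-di-tert-butyl-2,2'-bipyridine (3 mol %), B2pin2 (1.5 equiv), THF, 80 °C; then NaIO4 (3 equiv), NH4OAc, acetone/H2O, rt
Reagents that add atoms: bis(pinacolato)diboron, CC1(C)OB(OC1(C)C)B1OC(C)(C)C(C)(C)O1; water, O
Why: Iridium-catalysed C–H borylation under steric control, C6 being the only ring C–H without an ortho substituent (the free alcohol is borylated transiently and released on work-up), followed in the same flask by periodate cleavage of the pinacol ester.

Step 9
Reactants: 13 7-hydroxy-4H-chromen-4-one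
Product: 14 7-[(triisopropylsilyl)oxy]-4H-chromen-4-one
Conditions: TIPSCl (1.2 equiv), imidazole (2.5 equiv), DMF, rt
Reagents that add atoms: triisopropylsilyl chloride, CC(C)[Si](Cl)(C(C)C)C(C)C
Why: Standard silylation of the acidic 7-hydroxyl group, which keeps the chromone soluble and non-ionised in the coupling and is removed together with the other silyl ether at the end.

Step 10
Reactants: 12 [(3S)-3-hydroxy-2,2-dimethyl-8-[(triisopropylsilyl)oxy]chroman-6-yl]boronic acid; 14 7-[(triisopropylsilyl)oxy]-4H-chromen-4-one (1.5 equiv)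
Product: 15 (2S)-2-[(3S)-3-hydroxy-2,2-dimethyl-8-[(triisopropylsilyl)oxy]chroman-6-yl]-7-[(triisopropylsilyl)oxy]chroman-4-one
Conditions: Pd(OCOCF3)2 (7.5 mol %), (R)-t-BuPyOX [(R)-4-tert-butyl-2-(pyridin-2-yl)-4,5-dihydro-1,3-oxazole] (9 mol %), NH4PF6 (30 mol %), H2O (5 equiv), ClCH2CH2Cl, 60 °C, air
Reagents that add atoms: none
Why: Enantioselective conjugate addition of an arylboronic acid to a chromone by a cationic divalent-palladium pyridine-oxazoline catalyst, in which the ligand sets flavanone C2; the (R)-ligand is chosen because the face selectivity known for cyclic enones translates into the (2S) product (the ligand antipode would be used should the sense prove opposite), and the remote C3 centre should not interfere.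

Step 11
Reactants: 15 (2S)-2-[(3S)-3-hydroxy-2,2-dimethyl-8-[(triisopropylsilyl)oxy]chroman-6-yl]-7-[(triisopropylsilyl)oxy]chroman-4-one
Product: 16 (2S)-2-[(3S)-3,8-dihydroxy-2,2-dimethylchroman-6-yl]-7-hydroxychroman-4-one
Conditions: HF·pyridine, THF/pyridine, 0 °C to rt
Reagents that add atoms: none
Why: Fluoride-mediated cleavage of both aryl silyl ethers under non-basic conditions, which should spare the base-sensitive flavanone C2 centre and the tertiary alkyl aryl ether.

Compound list
1 | methyl 2-bromo-6-hydroxybenzoate | COC(=O)c1c(O)cccc1Br | starting material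
2 | methyl 2-hydroxy-6-vinylbenzoate | COC(=O)c1c(O)cccc1C=C | intermediate
3 | 2-(2-hydroxy-6-vinylphenyl)propan-2-ol | CC(C)(O)c1c(O)cccc1C=C | intermediate
4 | 2-{2-[(triisopropylsilyl)oxy]-6-vinylphenyl}propan-2-ol | CC(C)(O)c1c(O[Si](C(C)C)(C(C)C)C(C)C)cccc1C=C | intermediate
5 | 2-{2-[(triisopropylsilyl)oxy]-6-vinylphenyl}propan-2-yl hydroperoxide | CC(C)(OO)c1c(O[Si](C(C)C)(C(C)C)C(C)C)cccc1C=C | intermediate
6 | 2-{2-[(triisopropylsilyl)oxy]-6-vinylphenyl}propan-2-yl trifluoroperoxyacetate | CC(C)(OOC(=O)C(F)(F)F)c1c(O[Si](C(C)C)(C(C)C)C(C)C)cccc1C=C | intermediate (not isolated)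
7 | {2-[(triisopropylsilyl)oxy]-6-vinylphenyl}(propan-2-ylidene)oxonium trifluoroacetate | CC(C)=[O+]c1c(O[Si](C(C)C)(C(C)C)C(C)C)cccc1C=C.[O-]C(=O)C(F)(F)F | intermediate (not isolated)
8 | 2,2-dimethyl-8-[(triisopropylsilyl)oxy]-2H-chromene | CC1(C)C=Cc2cccc(O[Si](C(C)C)(C(C)C)C(C)C)c2O1 | intermediate
9 | (3S,4S)-3,4-epoxy-2,2-dimethyl-8-[(triisopropylsilyl)oxy]chroman | CC1(C)Oc2c(O[Si](C(C)C)(C(C)C)C(C)C)cccc2[C@@H]3O[C@H]13 | intermediate
10 | (3S)-2,2-dimethyl-8-[(triisopropylsilyl)oxy]chroman-3-ol | CC1(C)Oc2c(O[Si](C(C)C)(C(C)C)C(C)C)cccc2C[C@@H]1O | intermediate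
11 | (3S)-2,2-dimethyl-6-(4,4,5,5-tetramethyl-1,3,2-dioxaborolan-2-yl)-8-[(triisopropylsilyl)oxy]chroman-3-ol | CC1(C)Oc2c(O[Si](C(C)C)(C(C)C)C(C)C)cc(B3OC(C)(C)C(C)(C)O3)cc2C[C@@H]1O | intermediate (not isolated)
12 | [(3S)-3-hydroxy-2,2-dimethyl-8-[(triisopropylsilyl)oxy]chroman-6-yl]boronic acid | CC1(C)Oc2c(O[Si](C(C)C)(C(C)C)C(C)C)cc(B(O)O)cc2C[C@@H]1O | intermediate
13 | 7-hydroxy-4H-chromen-4-one | O=c1ccoc2cc(O)ccc12 | starting material
14 | 7-[(triisopropylsilyl)oxy]-4H-chromen-4-one | O=c1ccoc2cc(O[Si](C(C)C)(C(C)C)C(C)C)ccc12 | intermediate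
15 | (2S)-2-[(3S)-3-hydroxy-2,2-dimethyl-8-[(triisopropylsilyl)oxy]chroman-6-yl]-7-[(triisopropylsilyl)oxy]chroman-4-one | CC1(C)Oc2c(O[Si](C(C)C)(C(C)C)C(C)C)cc([C@@H]3CC(=O)c4ccc(O[Si](C(C)C)(C(C)C)C(C)C)cc4O3)cc2C[C@@H]1O | intermediate
16 | (2S)-2-[(3S)-3,8-dihydroxy-2,2-dimethylchroman-6-yl]-7-hydroxychroman-4-one | CC1(C)Oc2c(O)cc([C@@H]3CC(=O)c4ccc(O)cc4O3)cc2C[C@@H]1O | target

Total step count: 11
Longest linear sequence: 10 steps (steps 1–8, 10 and 11; step 9 prepares the coupling partner)

Steps most likely to fail

1. Step 5 (Proposed new method). The oxocarbenium ion may be captured by trifluoroacetate or adventitious water and fragment to phenol and acetone before the ring closes. The perester may instead ionise at its C–O bond, followed by cationic cyclisation onto the vinyl group. The styrene or the chromene may oligomerise under acid. Fallback with known chemistry: from 5 the hydroperoxide is deliberately cleaved under ordinary Hock conditions (TsOH cat., wet acetone, 0 °C) to 2-[(triisopropylsilyl)oxy]-6-vinylphenol F1 and acetone. F1 is O-alkylated with methyl 2-methylbut-3-en-2-yl carbonate and Pd(PPh3)4 (THF, 0 °C) to the 1,1-dimethylallyl ether triisopropyl{2-[(2-methylbut-3-en-2-yl)oxy]-3-vinylphenoxy}silane F2. Ring-closing metathesis of F2 with the second-generation Grubbs catalyst (CH2Cl2, 40 °C) closes C3=C4 and comes back to the route at chromene 8.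

2. Step 4. The electron-rich hydroperoxide may rearrange and fragment prematurely under the acid used to make it, or the cumyl-type cation may eliminate or cyclise during the SN1 perhydrolysis. Fallback: from 4 the tertiary alcohol is activated under basic conditions (Cl3CCN, DBU cat., CH2Cl2, 0 °C) as 2-{2-[(triisopropylsilyl)oxy]-6-vinylphenyl}propan-2-yl 2,2,2-trichloroacetimidate F3. Perhydrolysis of F3 with anhydrous ethereal H2O2 without mineral acid comes back to the route at hydroperoxide 5.

3. Step 10. Carbopalladation of the electron-rich 7-silyloxychromone may be slow enough for protodeboronation of the electron-rich boronic acid to win, and facial control may be incomplete or of the opposite sense. Fallback: from 12 and 14 the addition is run with an achiral catalyst (Pd(OCOCF3)2, 2,2'-bipyridine, same medium) to give 15 together with its flavanone C2 epimer, (2R)-2-[(3S)-3-hydroxy-2,2-dimethyl-8-[(triisopropylsilyl)oxy]chroman-6-yl]-7-[(triisopropylsilyl)oxy]chroman-4-one F4. The two diastereomers are separated by preparative HPLC. F4 is equilibrated through the ring-opened 2'-hydroxychalcone (piperidine cat., EtOH, rt) and resubmitted to the separation, which converges on 15.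

Further compounds
F1 | step 5 | 2-[(triisopropylsilyl)oxy]-6-vinylphenol | Oc1c(O[Si](C(C)C)(C(C)C)C(C)C)cccc1C=C
F2 | step 5 | triisopropyl{2-[(2-methylbut-3-en-2-yl)oxy]-3-vinylphenoxy}silane | C=CC(C)(C)Oc1c(O[Si](C(C)C)(C(C)C)C(C)C)cccc1C=C
F3 | step 4 | 2-{2-[(triisopropylsilyl)oxy]-6-vinylphenyl}propan-2-yl 2,2,2-trichloroacetimidate | CC(C)(OC(=N)C(Cl)(Cl)Cl)c1c(O[Si](C(C)C)(C(C)C)C(C)C)cccc1C=C
F4 | step 10 | (2R)-2-[(3S)-3-hydroxy-2,2-dimethyl-8-[(triisopropylsilyl)oxy]chroman-6-yl]-7-[(triisopropylsilyl)oxy]chroman-4-one | CC1(C)Oc2c(O[Si](C(C)C)(C(C)C)C(C)C)cc([C@H]3CC(=O)c4ccc(O[Si](C(C)C)(C(C)C)C(C)C)cc4O3)cc2C[C@@H]1O
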